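The pyridone ring (ring B) is treated as a ring-expanded isatin. The lactam nitrogen N-1, C2(=O) and the oxygen-bearing C3 already sit in the five-membered lactam, so only C4–H must be inserted between C3 and arene carbon C4a. Trimethylsilyldiazomethane does this in one flask: addition to the ketone, loss of nitrogen with a 1,2-aryl shift, enolisation to the 3-hydroxy-2-quinolinone, and O-methylation. The precursor is an isatin with the protected guaiacyl-type benzyl group at C6 and a MOM-protected oxygen at C7. Its contiguous N/O/benzyl pattern comes from a 1,2,3-trisubstituted nitroarene by Negishi benzylation, Bartoli annulation and indole oxidation. Orthogonal MOM and benzyl ethers then direct sulfation to O8.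

Key step: step 6

Assumption: the target is taken as the free aryl hydrogen sulfate exactly as drawn; because such acids hydrolyse under their own acidity, the sulfate is carried as its triethylammonium salt and protonated only in the very last operation.

Step 1
Reactants: 1 2-bromo-6-nitrophenol
Product: 2 1-bromo-2-(methoxymethoxy)-3-nitrobenzene
Conditions: MOMCl (1.3 equiv), K2CO3 (2 equiv), DMF, 0 °C to rt
Reagents that add atoms: chloromethyl methyl ether, COCCl
Why: Williamson-type O-alkylation of the acidic nitrophenoxide with the very reactive α-chloro ether should be fast despite the two ortho groups, and the acetal formed is inert to organozinc, Grignard and amine reagents yet leaves later under acid that spares a benzyl ether.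

Step 2
Reactants: 3 4-benzyloxy-3-methoxybenzyl alcohol
Product: 4 4-benzyloxy-3-methoxybenzyl chloride
Conditions: SOCl2 (1.1 equiv), CH2Cl2, 0 °C to rt; evaporation with toluene
Reagents that add atoms: thionyl chloride, O=S(Cl)Cl
Why: Chlorodehydroxylation through the chlorosulfite is easy for this electron-rich benzylic alcohol, gives only gaseous co-products, and the chloride is used at once because it solvolyses readily.

Step 3
Reactants: 4 4-benzyloxy-3-methoxybenzyl chloride; 2 1-bromo-2-(methoxymethoxy)-3-nitrobenzene
Product: 6 1-(4-benzyloxy-3-methoxybenzyl)-2-(methoxymethoxy)-3-nitrobenzene, via 4-benzyloxy-3-methoxybenzylzinc chloride 5 (not isolated)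
Conditions: (a) activated Zn dust (1.5 equiv), LiCl (1.5 equiv), THF, 0 °C to rt; (b) supernatant of 5 (1.3 equiv) added to 2, Pd(OAc)2 (2 mol %), SPhos (2-dicyclohexylphosphino-2',6'-dimethoxybiphenyl, 4 mol %), THF, rt to 40 °C
Reagents that add atoms: zinc, [Zn] (kept only in 5)
Why: LiCl-assisted direct zinc insertion into a benzylic chloride keeps Wurtz dimerisation low at or below room temperature, and the Negishi sp2–sp3 cross-coupling that follows tolerates the nitro group and the acetal, the benzyl partner having no β-hydrogen that could divert the palladium intermediate.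

Step 4
Reactants: 6 1-(4-benzyloxy-3-methoxybenzyl)-2-(methoxymethoxy)-3-nitrobenzene; 7 vinylmagnesium bromide
Product: 8 6-(4-benzyloxy-3-methoxybenzyl)-7-(methoxymethoxy)-1H-indole
Conditions: 7 (1.0 M in THF, 3.5 equiv), THF, −40 °C; sat. aq NH4Cl
Reagents that add atoms: vinylmagnesium bromide, C=C[Mg]Br
Why: Bartoli indole synthesis, in which the first equivalent takes the nitro group to the nitroso stage, the second adds to its oxygen and the N-aryl-O-vinylhydroxylamine undergoes a [3,3]-sigmatropic shift that the buttressed ortho MOM ether accelerates and that can end only at the single hydrogen-bearing ortho carbon, the third equivalent serving as base before cyclisation and dehydration.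

Step 5
Reactants: 8 6-(4-benzyloxy-3-methoxybenzyl)-7-(methoxymethoxy)-1H-indole
Product: 9 6-(4-benzyloxy-3-methoxybenzyl)-7-(methoxymethoxy)indoline-2,3-dione (the isatin)
Conditions: I2 (1.2 equiv, recycled by the peroxide), t-BuOOH (70% aq, 5 equiv), DMSO, 60–80 °C, stopped at full conversion; aq Na2S2O3
Reagents that add atoms: tert-butyl hydroperoxide, CC(C)(C)OO
Why: The iodine/hydroperoxide oxidation of N–H indoles to isatins (C3 iodination followed by peroxide oxygenation of C2 and C3) should begin at the enamine-like C2=C3 bond, by far the most electron-rich site, and the hydrogen iodide formed is re-oxidised to iodine, which keeps the medium mild enough for the acetal and the diarylmethane.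

Step 6
Reactants: 9 6-(4-benzyloxy-3-methoxybenzyl)-7-(methoxymethoxy)indoline-2,3-dione; 10 trimethylsilyldiazomethane
Product: 12 7-(4-benzyloxy-3-methoxybenzyl)-3-methoxy-8-(methoxymethoxy)quinolin-2(1H)-one, via 3-hydroxy-2-quinolinone 11 (not isolated)
Conditions: 10 (2.0 M in hexanes, 1.2 equiv, then 1.5 equiv more once 9 is consumed), Et3N (2 equiv), EtOH–CH2Cl2, 0 °C to rt; AcOH quench
Reagents that add atoms: trimethylsilyldiazomethane, C[Si](C)(C)C=[N+]=[N-]
Why: The nucleophilic carbon of 10 adds to the C3 ketone of 9, and the β-oxido diazonium ion expels N2 while arene carbon C3a shifts onto the former diazo carbon, which creates the C3–C4 and C4–C4a bonds of the quinolinone; ethanol then takes the silyl group and the 2,3-dione enolises to aromatic 11. The closest known reaction type is the Buchner–Curtius–Schlotterbeck (Eistert) homologation of isatins with diazomethane or its trimethylsilyl analogue, an established entry to 3-hydroxy- and 3-methoxy-2-quinolinones of the viridicatin family. The six-membered pyridone ring is closed by one-carbon ring expansion of the five-membered lactam (insertion into the C3–C3a bond), not by a cyclisation at nitrogen or at a carbonyl group. No stereocentre is formed. Attack at the ketone rather than at C2 follows from the amide stabilisation of the C2 carbonyl, and aryl migration should beat acyl migration and epoxide closure because C3a belongs to an electron-rich ring (next to the anilide carbon C7a and para to the alkyl-type benzyl donor) whereas C2 is electron-poor. The second charge of 10, desilylated by ethanol to diazomethane, should methylate only the enolic 3-OH, the sole acidic O–H since both phenols are masked, while the lactam N–H is much less acidic and is screened by the neighbouring 8-OMOM group.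

Step 7
Reactants: 12 7-(4-benzyloxy-3-methoxybenzyl)-3-methoxy-8-(methoxymethoxy)quinolin-2(1H)-one
Product: 13 7-(4-benzyloxy-3-methoxybenzyl)-8-hydroxy-3-methoxyquinolin-2(1H)-one
Conditions: HCl (about 1 M), MeOH–THF, 40 °C
Reagents that add atoms: none
Why: Acid-catalysed acetal exchange (MOM cleavage through the oxocarbenium ion, which methanol traps) is far faster than any attack on the benzyl ether, the aryl methyl ether or the 3-methoxy lactam, so O8–H should emerge as the only free phenol.

Step 8
Reactants: 13 7-(4-benzyloxy-3-methoxybenzyl)-8-hydroxy-3-methoxyquinolin-2(1H)-one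
Product: 14 triethylammonium 7-(4-benzyloxy-3-methoxybenzyl)-3-methoxy-2-oxo-1,2-dihydroquinolin-8-yl sulfate
Conditions: SO3·NEt3 (3 equiv), Et3N (2 equiv), DMF, 50 °C; water quench; silica, CH2Cl2–MeOH–Et3N
Reagents that add atoms: sulfur trioxide–triethylamine complex, CC[N+](CC)(CC)S(=O)(=O)[O-]
Why: O-sulfation of a phenol with a sulfur trioxide–amine complex goes to O8 because it is the only O–H left, warming offsets the flanking benzyl and N–H groups, any N-sulfonated lactam reverts on aqueous work-up, and the salt form keeps the aryl sulfate away from acid.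

Step 9
Reactants: 14 triethylammonium 7-(4-benzyloxy-3-methoxybenzyl)-3-methoxy-2-oxo-1,2-dihydroquinolin-8-yl sulfate
Product: 16 scolopendrine [7-(4-hydroxy-3-methoxybenzyl)-3-methoxy-2-oxo-1,2-dihydroquinolin-8-yl hydrogen sulfate], via scolopendrine triethylammonium salt 15 (not isolated)
Conditions: H2 (1 atm), 10% Pd/C, MeOH, rt, no free amine added; filtration; Dowex 50WX8 (H+ form), MeOH–H2O, 0 °C; lyophilisation
Reagents that add atoms: none
Why: Catalytic hydrogenolysis cleaves the O-benzyl bond while aryl sulfate monoester salts, the diarylmethane C–C bonds and the 2-quinolinone are not reduced at one atmosphere, and cold cation exchange then swaps triethylammonium for a proton.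

Compound list (no compound of the main route has a stereocentre)
1 | 2-bromo-6-nitrophenol | Oc1c(Br)cccc1[N+](=O)[O-] | starting material
2 | 1-bromo-2-(methoxymethoxy)-3-nitrobenzene | COCOc1c(Br)cccc1[N+](=O)[O-] | intermediate
3 | 4-benzyloxy-3-methoxybenzyl alcohol | COc1cc(CO)ccc1OCc1ccccc1 | starting material
4 | 4-benzyloxy-3-methoxybenzyl chloride | COc1cc(CCl)ccc1OCc1ccccc1 | intermediate
5 | 4-benzyloxy-3-methoxybenzylzinc chloride (THF solution, not isolated) | COc1cc(C[Zn]Cl)ccc1OCc1ccccc1 | intermediate
6 | 1-(4-benzyloxy-3-methoxybenzyl)-2-(methoxymethoxy)-3-nitrobenzene | COCOc1c(Cc2ccc(OCc3ccccc3)c(OC)c2)cccc1[N+](=O)[O-] | intermediate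
7 | vinylmagnesium bromide | C=C[Mg]Br | starting material
8 | 6-(4-benzyloxy-3-methoxybenzyl)-7-(methoxymethoxy)-1H-indole | COCOc1c(Cc2ccc(OCc3ccccc3)c(OC)c2)ccc2cc[nH]c12 | intermediate
9 | 6-(4-benzyloxy-3-methoxybenzyl)-7-(methoxymethoxy)indoline-2,3-dione | COCOc1c(Cc2ccc(OCc3ccccc3)c(OC)c2)ccc2c1NC(=O)C2=O | intermediate
10 | trimethylsilyldiazomethane | C[Si](C)(C)C=[N+]=[N-] | starting material
11 | 7-(4-benzyloxy-3-methoxybenzyl)-3-hydroxy-8-(methoxymethoxy)quinolin-2(1H)-one (not isolated) | COCOc1c(Cc2ccc(OCc3ccccc3)c(OC)c2)ccc2cc(O)c(=O)[nH]c12 | intermediate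
12 | 7-(4-benzyloxy-3-methoxybenzyl)-3-methoxy-8-(methoxymethoxy)quinolin-2(1H)-one | COCOc1c(Cc2ccc(OCc3ccccc3)c(OC)c2)ccc2cc(OC)c(=O)[nH]c12 | intermediate
13 | 7-(4-benzyloxy-3-methoxybenzyl)-8-hydroxy-3-methoxyquinolin-2(1H)-one | COc1cc(Cc2ccc3cc(OC)c(=O)[nH]c3c2O)ccc1OCc1ccccc1 | intermediate
14 | triethylammonium 7-(4-benzyloxy-3-methoxybenzyl)-3-methoxy-2-oxo-1,2-dihydroquinolin-8-yl sulfate | COc1cc(Cc2ccc3cc(OC)c(=O)[nH]c3c2OS(=O)(=O)[O-])ccc1OCc1ccccc1.CC[NH+](CC)CC | intermediate
15 | triethylammonium 7-(4-hydroxy-3-methoxybenzyl)-3-methoxy-2-oxo-1,2-dihydroquinolin-8-yl sulfate (not isolated) | COc1cc(Cc2ccc3cc(OC)c(=O)[nH]c3c2OS(=O)(=O)[O-])ccc1O.CC[NH+](CC)CC | intermediate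
16 | scolopendrine | COc1cc(Cc2ccc3cc(OC)c(=O)[nH]c3c2OS(=O)(=O)O)ccc1O | target

Total step count: 9. Longest linear sequence: 8 steps (1 → 2 → 6 → 8 → 9 → 12 → 13 → 14 → 16; the branch from 3 through 4 is equally long).

Steps most likely to fail

Step 5.
- **What may go wrong:** The oxidant may not stop at the pyrrole ring. Hydrogen abstraction at the doubly benzylic methylene, iodination of the dialkoxyarene, or hydrolysis of the acetal by transient hydrogen iodide could all compete.
- **Fallback:** It sets out from 2 and comes back at 12, bringing in the benzyl group only after the oxidative and ring-expansion stages.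
- Bromide 2 undergoes the Bartoli reaction with 7 (THF, −40 °C) to give 6-bromo-7-(methoxymethoxy)-1H-indole F1.
- This simple indole has no benzylic C–H and no dialkoxyarene. It is oxidised with I2/t-BuOOH in DMSO to 6-bromo-7-(methoxymethoxy)indoline-2,3-dione F2.
- Reagent 10 with Et3N in EtOH expands F2 through 7-bromo-3-hydroxy-8-(methoxymethoxy)quinolin-2(1H)-one F3 to 7-bromo-3-methoxy-8-(methoxymethoxy)quinolin-2(1H)-one F4.
- Negishi coupling of F4 with 5 then gives 12. It uses Pd(OAc)2, SPhos and THF, with slow addition and one extra equivalent of 5 to allow for the lactam N–H.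

Step 4.
- **What may go wrong:** The Grignard reagent may carry the nitro group down to the aniline stage faster than the sigmatropic pathway runs. Little indole would then form from advanced material.
- **Fallback:** It sets out from 6 and comes back at 9, bypassing 8 by a Gassman-type isatin construction.
- Fe/NH4Cl in aqueous EtOH reduces 6 to 3-(4-benzyloxy-3-methoxybenzyl)-2-(methoxymethoxy)aniline F5.
- The chlorosulfonium salt is made from ethyl (methylthio)acetate and SO2Cl2 with 1,8-bis(dimethylamino)naphthalene in CH2Cl2 at −78 °C. It is treated with F5 and then Et3N.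
- The resulting ylide rearranges by a [2,3]-shift (Sommelet–Hauser type) to the only free ortho carbon, giving ethyl 2-[2-amino-4-(4-benzyloxy-3-methoxybenzyl)-3-(methoxymethoxy)phenyl]-2-(methylthio)acetate F6.
- F6 lactamises on warming in toluene with a trace of AcOH to 6-(4-benzyloxy-3-methoxybenzyl)-7-(methoxymethoxy)-3-(methylthio)indolin-2-one F7.
- NCS in CH2Cl2 gives 3-chloro-6-(4-benzyloxy-3-methoxybenzyl)-7-(methoxymethoxy)-3-(methylthio)indolin-2-one F8.
- Brief hydrolysis of F8 with HgO and BF3·OEt2 in aqueous THF delivers 9.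

Step 6.
- **What may go wrong:** The adduct may collapse to the spiro-epoxide instead of undergoing the aryl shift, or methylation may run on to the lactam nitrogen or O2 while excess diazoalkane is present.
- **Fallback:** It sets out from 9 and comes back at 11. It keeps the same carbon insertion but separates addition, migration and methylation.
- Ethyl diazoacetate with catalytic DBU in EtOH adds in aldol fashion to the C3 ketone, giving ethyl 2-diazo-2-[6-(4-benzyloxy-3-methoxybenzyl)-3-hydroxy-7-(methoxymethoxy)-2-oxoindolin-3-yl]acetate F9.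
- Rh2(OAc)4 (1 mol %) converts F9 through the rhodium carbene and a 1,2-aryl shift into ethyl 7-(4-benzyloxy-3-methoxybenzyl)-3-hydroxy-8-(methoxymethoxy)-2-oxo-1,2-dihydroquinoline-4-carboxylate F10.
- LiOH in aqueous THF gives 7-(4-benzyloxy-3-methoxybenzyl)-3-hydroxy-8-(methoxymethoxy)-2-oxo-1,2-dihydroquinoline-4-carboxylic acid F11.
- F11 is a β-keto acid in its 3-oxo tautomer and should lose CO2 on heating in diphenyl ether to give 11, now isolated.
- One equivalent of 10 in toluene–MeOH, as in the second stage of step 6, then gives 12.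

Further compounds
F1 | step 5 | 6-bromo-7-(methoxymethoxy)-1H-indole | COCOc1c(Br)ccc2cc[nH]c12
F2 | step 5 | 6-bromo-7-(methoxymethoxy)indoline-2,3-dione | COCOc1c(Br)ccc2c1NC(=O)C2=O
F3 | step 5 | 7-bromo-3-hydroxy-8-(methoxymethoxy)quinolin-2(1H)-one | COCOc1c(Br)ccc2cc(O)c(=O)[nH]c12
F4 | step 5 | 7-bromo-3-methoxy-8-(methoxymethoxy)quinolin-2(1H)-one | COCOc1c(Br)ccc2cc(OC)c(=O)[nH]c12
F5 | step 4 | 3-(4-benzyloxy-3-methoxybenzyl)-2-(methoxymethoxy)aniline | COCOc1c(Cc2ccc(OCc3ccccc3)c(OC)c2)cccc1N
F6 | step 4 | ethyl 2-[2-amino-4-(4-benzyloxy-3-methoxybenzyl)-3-(methoxymethoxy)phenyl]-2-(methylthio)acetate (racemic) | CCOC(=O)C(SC)c1ccc(Cc2ccc(OCc3ccccc3)c(OC)c2)c(OCOC)c1N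
F7 | step 4 | 6-(4-benzyloxy-3-methoxybenzyl)-7-(methoxymethoxy)-3-(methylthio)indolin-2-one (racemic) | COCOc1c(Cc2ccc(OCc3ccccc3)c(OC)c2)ccc2c1NC(=O)C2SC
F8 | step 4 | 3-chloro-6-(4-benzyloxy-3-methoxybenzyl)-7-(methoxymethoxy)-3-(methylthio)indolin-2-one (racemic) | COCOc1c(Cc2ccc(OCc3ccccc3)c(OC)c2)ccc2c1NC(=O)C2(Cl)SC
F9 | step 6 | ethyl 2-diazo-2-[6-(4-benzyloxy-3-methoxybenzyl)-3-hydroxy-7-(methoxymethoxy)-2-oxoindolin-3-yl]acetate (racemic) | CCOC(=O)C(=[N+]=[N-])C1(O)C(=O)Nc2c(OCOC)c(Cc3ccc(OCc4ccccc4)c(OC)c3)ccc12
F10 | step 6 | ethyl 7-(4-benzyloxy-3-methoxybenzyl)-3-hydroxy-8-(methoxymethoxy)-2-oxo-1,2-dihydroquinoline-4-carboxylate | CCOC(=O)c1c(O)c(=O)[nH]c2c(OCOC)c(Cc3ccc(OCc4ccccc4)c(OC)c3)ccc12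
F11 | step 6 | 7-(4-benzyloxy-3-methoxybenzyl)-3-hydroxy-8-(methoxymethoxy)-2-oxo-1,2-dihydroquinoline-4-carboxylic acid | OC(=O)c1c(O)c(=O)[nH]c2c(OCOC)c(Cc3ccc(OCc4ccccc4)c(OC)c3)ccc12
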